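## Retrosynthetic overview

1. Target 30 ⇐ macrocyclic diol 29: the last step is a C7‑hydroxyl‑directed epoxidation that forms both epoxide C–O bonds (C5, C6); the oxirane is the second and last ring formed.
2. The 11‑membered carbocycle (first ring) ⇐ seco alkenyl iodide–aldehyde 25: Ni/Cr ring closure at C8–C9, then oxidation to the Z‑enone.
3. Seco chain ⇐ West alkyne 14 + East enal 19: catalytic asymmetric alkynylation at C3–C4 (sets C4), acylation with 3‑methylbut‑2‑enoyl chloride, cis semi‑hydrogenation (Z‑C2=C3).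
4. West 14 ⇐ geraniol: Cu‑catalysed SN2′ alkynylation (C1 quaternary centre), hydroboration–oxidation, Z‑selective iodo‑olefination (C9=C10).
5. East 19 ⇐ racemic 2‑ethenyloxirane: new Pd‑catalysed dynamic kinetic asymmetric C7–O bond formation with Et3SiOH (sets C7, the centre that steers the final epoxidation), then cross‑metathesis with methacrolein.

Convention (one line): locants C1–C11 are the ring carbons of the target: C1 quaternary carbon (CH3, 4‑methylpent‑3‑enyl), C2=C3 Z‑alkene, C4 ester carbinol, C5(CH3)/C6 epoxide, C7 carbinol, C8 ketone, C9(CH2OH)=C10 enone, C11 methylene. The ligand antipodes given are the expected ones and would be confirmed by Mosher analysis on the first batch.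

## Route

Step 1
Reactants: 1 geraniol
Product: 2 geranyl diethyl phosphate
Conditions: (EtO)2P(O)Cl (1.2 equiv), pyridine, CH2Cl2, 0 °C to rt
Reagents that add atoms: diethyl chlorophosphate, CCOP(=O)(Cl)OCC
Why: Phosphorylation of the primary allylic alcohol (phosphate ester formation) gives the leaving group needed for copper‑catalysed SN2′ substitution; no stereocentre is involved.

Step 2
Reactants: 2 geranyl diethyl phosphate; 3 ethynyltrimethylsilane
Product: 5 (S)-(3-ethenyl-3,7-dimethyloct-6-en-1-yn-1-yl)trimethylsilane, via alkynylalane 4 (not isolated)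
Conditions: 3, i-Bu2AlH, Et3N (5 mol%), hexanes, rt; then 2, CuCl2·2H2O (2.5 mol%), chiral sulfonate-bearing imidazolinium salt (NHC precursor, 3 mol%, antipode giving S), THF, −15 °C
Reagents that add atoms: none
Why: Copper‑catalysed enantioselective allylic substitution (SN2′) with an in situ alkynylalane: the sulfonate‑bridged NHC–Cu complex transfers the alkynyl group to the γ‑carbon of the E‑trisubstituted allyl phosphate from one enantioface, creating the C1 quaternary stereocentre (S) and the vinyl group that becomes C11–C10.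

Step 3
Reactants: 5 (S)-(3-ethenyl-3,7-dimethyloct-6-en-1-yn-1-yl)trimethylsilane
Product: 8 (3S)-3-ethynyl-3,7-dimethyloct-6-en-1-ol, via alkylborane 6 (not isolated), via silylalkynol 7 (not isolated)
Conditions: 9-BBN-H (1.2 equiv), THF, 0 °C to rt; then aq NaOH, 30% H2O2, MeOH, 0 °C to rt
Reagents that add atoms: hydrogen peroxide, OO
Why: Anti‑Markovnikov hydroboration–oxidation: 9‑BBN‑H adds only to the monosubstituted vinyl group (the trisubstituted alkene and the silylalkyne are far slower), alkaline peroxide gives the primary alcohol (C10), and the same base in MeOH cleaves the C(sp)–Si bond; C1 is untouched.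

Step 4
Reactants: 8 (3S)-3-ethynyl-3,7-dimethyloct-6-en-1-ol
Product: 9 (3S)-3-ethynyl-3,7-dimethyloct-6-enal
Conditions: Dess–Martin periodinane, CH2Cl2, 0 °C to rt
Reagents that add atoms: none
Why: Dess–Martin oxidation of the primary alcohol to the aldehyde; the β‑quaternary centre cannot epimerise.

Step 5
Reactants: 9 (3S)-3-ethynyl-3,7-dimethyloct-6-enal; 10 ethyl (triphenylphosphoranylidene)acetate
Product: 12 ethyl (2Z,5S)-5-ethynyl-2-iodo-5,9-dimethyldeca-2,8-dienoate, via iodo ylide 11 (not isolated)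
Conditions: 10, N-iodosuccinimide, CH2Cl2, −20 °C; then 9, −20 °C to rt
Reagents that add atoms: N-iodosuccinimide, O=C1CCC(=O)N1I
Why: One‑pot ylide iodination and Wittig olefination: the stabilised iodo ylide reacts under thermodynamic control to put the ester trans to the alkyl chain, i.e. iodine cis to C11 (2Z), which fixes the C9=C10 geometry of the target; the minor E isomer is removed by chromatography.

Step 6
Reactants: 12 ethyl (2Z,5S)-5-ethynyl-2-iodo-5,9-dimethyldeca-2,8-dienoate
Product: 13 (2Z,5S)-5-ethynyl-2-iodo-5,9-dimethyldeca-2,8-dien-1-ol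
Conditions: i-Bu2AlH (2.2 equiv), CH2Cl2, −78 °C; aqueous work-up
Reagents that add atoms: none
Why: 1,2‑Reduction of the α‑iodo enoate with i‑Bu2AlH at −78 °C (ester reduction) gives the allylic alcohol without touching the alkenyl iodide or the alkyne.

Step 7
Reactants: 13 (2Z,5S)-5-ethynyl-2-iodo-5,9-dimethyldeca-2,8-dien-1-ol
Product: 14 tert-butyl{[(2Z,5S)-5-ethynyl-2-iodo-5,9-dimethyldeca-2,8-dien-1-yl]oxy}dimethylsilane (West fragment)
Conditions: t-BuMe2SiCl, imidazole, DMF, rt
Reagents that add atoms: tert-butylchlorodimethylsilane, CC(C)(C)[Si](C)(C)Cl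
Why: Silyl ether formation protects the primary allylic hydroxyl as a t‑BuMe2Si ether that survives the later Swern step.

Step 8
Reactants: 15 racemic 2-ethenyloxirane
Product: 17 (3S)-3,4-bis[(triethylsilyl)oxy]but-1-ene, via silyloxybutenol 16 (not isolated)
Conditions: Et3SiOH (1.0 equiv), 15 (1.2 equiv), Pd2(dba)3·CHCl3 (1 mol%), (R,R)-DACH-naphthyl Trost ligand (3 mol%, antipode chosen to give S), Et3B (2 mol%), CH2Cl2, rt; then imidazole, Et3SiCl, 0 °C
Reagents that add atoms: triethylsilanol, CC[Si](O)(CC)CC; chlorotriethylsilane, CC[Si](Cl)(CC)CC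
Why: Proposed new method: a trialkylsilanol serves as the oxygen pronucleophile in a Pd/borane dynamic kinetic asymmetric allylic etherification of a racemic vinyl epoxide; zerovalent palladium ionises both enantiomers of 15 to π‑allyl/alkoxide zwitterions that interconvert by π–σ–π faster than they are captured, Et3B links the alkoxide and Et3SiOH as a borate that delivers the silanolate oxygen to the internal allyl terminus inside the chiral ligand pocket, so the C7–O bond and the S stereocentre are formed together (closest known type: Pd/Et3B asymmetric allylic substitution of vinyl epoxides with alcohol or hydrogencarbonate nucleophiles, and Ph3SiOH as a hydroxide surrogate in racemic Pd allylation), and the free primary hydroxyl is then capped in the same flask with Et3SiCl (silyl ether formation).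

Step 9
Reactants: 17 (3S)-3,4-bis[(triethylsilyl)oxy]but-1-ene; 18 methacrolein
Product: 19 (2E,4S)-2-methyl-4,5-bis[(triethylsilyl)oxy]pent-2-enal (East fragment)
Conditions: 18 (5 equiv), second-generation Hoveyda–Grubbs catalyst RuCl2(H2IMes)(=CH-C6H4-2-OiPr) (5 mol%), CH2Cl2, 40 °C
Reagents that add atoms: none
Why: Olefin cross‑metathesis with excess methacrolein gives the thermodynamically preferred E‑trisubstituted enal (C5=C6) with loss of ethene; the C7 stereocentre is not affected.

Step 10
Reactants: 14 West fragment; 19 East fragment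
Product: 21 seco alkynol (1S,4S,7S; C4–OH, C2≡C3), via alkynylzinc 20 (not isolated)
Conditions: 14 (1.2 equiv), Me2Zn (3 equiv), (R,R)-ProPhenol (20 mol%, antipode selected to give 4S), Ph3PO (40 mol%), toluene, 0 °C; then 19, 4 °C; aq NH4Cl
Reagents that add atoms: none
Why: Zinc–ProPhenol catalysed asymmetric alkynylation of an enal: the dinuclear zinc catalyst adds the in situ alkynylzinc to one face of the aldehyde under catalyst control, forming C3–C4 and setting the C4 carbinol (S here, R in the target once C2≡C3 is reduced, same spatial arrangement); material carrying the minor C1 enantiomer from step 2 becomes a separable diastereomer.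

Step 11
Reactants: 21 seco alkynol; 22 3-methylbut-2-enoyl chloride
Product: 23 seco alkynyl 3-methylbut-2-enoate (1S,4S,7S)
Conditions: 22 (1.5 equiv), pyridine, DMAP (10 mol%), CH2Cl2, 0 °C
Reagents that add atoms: none
Why: Acylation of the secondary alcohol with the acid chloride (esterification) installs the 3‑methylbut‑2‑enoate; pyridine instead of Et3N avoids deconjugation through the vinylketene.

Step 12
Reactants: 23 seco alkynyl 3-methylbut-2-enoate
Product: 24 seco (2Z)-alkene ester (1S,4R,7S)
Conditions: H2 (1 atm), Pd/CaCO3 poisoned with Pb(OAc)2 (Lindlar catalyst), quinoline, EtOAc, 0 °C to rt, stopped at 1 equiv H2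
Reagents that add atoms: none
Why: Lindlar semi‑hydrogenation: syn delivery of H2 on poisoned palladium converts the C2≡C3 alkyne into the Z‑alkene, and quinoline plus stopping at one equivalent spares the hindered alkenyl iodide and the trisubstituted alkenes.

Step 13
Reactants: 24 seco (2Z)-alkene ester
Product: 25 seco C8 aldehyde (1S,4R,7S)
Conditions: (COCl)2, DMSO, CH2Cl2, −78 °C; 24, −78 to −40 °C; Et3N, −78 to 0 °C
Reagents that add atoms: none
Why: Direct Swern oxidation of a primary triethylsilyl ether: the chlorosulfonium salt cleaves and oxidises only the primary Et3Si ether to the aldehyde, the secondary Et3Si and the primary t‑BuMe2Si ethers survive, and the low temperature keeps the α‑silyloxy β,γ‑unsaturated aldehyde from epimerising at C7.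

Step 14
Reactants: 25 seco C8 aldehyde
Product: 27 macrocyclic C8 carbinol (1S,4R,7S; both C8 epimers), via alkenylchromium 26 (not isolated)
Conditions: CrCl2 (10 equiv), NiCl2 (0.1 equiv), degassed DMSO/THF, rt, 25 added by syringe pump to 2 mM
Reagents that add atoms: none
Why: Intramolecular Nozaki–Hiyama–Kishi reaction: nickel‑catalysed activation of the alkenyl iodide, transmetalation to trivalent chromium and chemoselective addition to the aldehyde (esters tolerated) close the 11‑membered ring at C8–C9 with retention of the Z alkenyl geometry, the three alkenes pre‑folding the chain; the C8 configuration is irrelevant because it is oxidised next.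

Step 15
Reactants: 27 macrocyclic C8 carbinol
Product: 28 macrocyclic enone bis-silyl ether (1S,4R,7S)
Conditions: Dess–Martin periodinane, CH2Cl2, 0 °C
Reagents that add atoms: none
Why: Dess–Martin oxidation of the allylic C8 alcohol converges both epimers to the Z‑enone without base, so C7 and the enone geometry are preserved.

Step 16
Reactants: 28 macrocyclic enone bis-silyl ether
Product: 29 macrocyclic diol (1S,4R,7S; C7–OH, CH2OH)
Conditions: HF·pyridine, pyridine, THF, 0 °C to rt
Reagents that add atoms: none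
Why: Buffered fluoride cleavage of both silyl ethers (desilylation) is mild enough to avoid enolisation at C7 of the α‑ketol and leaves the allylic ester intact.

Step 17
Reactants: 29 macrocyclic diol
Product: 30 target CNP0163063.1 (1S,4R,5S,6S,7S; 2Z,9Z)
Conditions: Ti(OiPr)4 (0.3 equiv), t-BuOOH (2 equiv, in decane), 4 Å molecular sieves, CH2Cl2, −20 °C
Reagents that add atoms: tert-butyl hydroperoxide, CC(C)(C)OO
Why: Hydroxyl‑directed epoxidation (Ti(OiPr)4/t‑BuOOH, Sharpless type without tartrate): the C7 alkoxide binds titanium and the peroxide, A(1,3) strain with the C5 methyl holds H‑7 in the alkene plane so oxygen is delivered to the exposed face of the E‑C5=C6 alkene syn to O‑7 (threo), giving 5S,6S, while the electron‑poor enone and enoate alkenes and the non‑allylic C2=C3 and side‑chain alkenes do not react.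

## Compound list

1 | geraniol, (2E)-3,7-dimethylocta-2,6-dien-1-ol | CC(C)=CCC/C(C)=C/CO | starting material
2 | geranyl diethyl phosphate | CC(C)=CCC/C(C)=C/COP(=O)(OCC)OCC | intermediate
3 | ethynyltrimethylsilane | C#C[Si](C)(C)C | starting material
4 | diisobutyl[(trimethylsilyl)ethynyl]alane | CC(C)C[Al](CC(C)C)C#C[Si](C)(C)C | intermediate
5 | (S)-(3-ethenyl-3,7-dimethyloct-6-en-1-yn-1-yl)trimethylsilane | CC(C)=CCC[C@](C=C)(C)C#C[Si](C)(C)C | intermediate
6 | 9-{(3R)-3,7-dimethyl-3-[(trimethylsilyl)ethynyl]oct-6-en-1-yl}-9-borabicyclo[3.3.1]nonane (R by CIP change only) | CC(C)=CCC[C@](CCB1C2CCCC1CCC2)(C)C#C[Si](C)(C)C | intermediate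
7 | (3S)-3,7-dimethyl-3-[(trimethylsilyl)ethynyl]oct-6-en-1-ol | CC(C)=CCC[C@](CCO)(C)C#C[Si](C)(C)C | intermediate
8 | (3S)-3-ethynyl-3,7-dimethyloct-6-en-1-ol | CC(C)=CCC[C@](CCO)(C)C#C | intermediate
9 | (3S)-3-ethynyl-3,7-dimethyloct-6-enal | CC(C)=CCC[C@](CC=O)(C)C#C | intermediate
10 | ethyl (triphenylphosphoranylidene)acetate | CCOC(=O)C=P(c1ccccc1)(c1ccccc1)c1ccccc1 | starting material
11 | ethyl iodo(triphenylphosphoranylidene)acetate | CCOC(=O)C(I)=P(c1ccccc1)(c1ccccc1)c1ccccc1 | intermediate
12 | ethyl (2Z,5S)-5-ethynyl-2-iodo-5,9-dimethyldeca-2,8-dienoate | CC(C)=CCC[C@](C/C=C(\I)C(=O)OCC)(C)C#C | intermediate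
13 | (2Z,5S)-5-ethynyl-2-iodo-5,9-dimethyldeca-2,8-dien-1-ol | CC(C)=CCC[C@](C/C=C(\I)CO)(C)C#C | intermediate
14 | tert-butyl{[(2Z,5S)-5-ethynyl-2-iodo-5,9-dimethyldeca-2,8-dien-1-yl]oxy}dimethylsilane (West fragment) | CC(C)=CCC[C@](C/C=C(\I)CO[Si](C)(C)C(C)(C)C)(C)C#C | intermediate
15 | racemic 2-ethenyloxirane (butadiene monoxide) | C=CC1CO1 | starting material
16 | (2S)-2-[(triethylsilyl)oxy]but-3-en-1-ol | C=C[C@H](O[Si](CC)(CC)CC)CO | intermediate
17 | (3S)-3,4-bis[(triethylsilyl)oxy]but-1-ene | C=C[C@H](O[Si](CC)(CC)CC)CO[Si](CC)(CC)CC | intermediate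
18 | methacrolein (2-methylprop-2-enal) | CC(=C)C=O | starting material
19 | (2E,4S)-2-methyl-4,5-bis[(triethylsilyl)oxy]pent-2-enal (East fragment) | O=C/C(C)=C/[C@H](O[Si](CC)(CC)CC)CO[Si](CC)(CC)CC | intermediate
20 | methylzinc acetylide of 14 (Zn on C3) | CC(C)=CCC[C@](C/C=C(\I)CO[Si](C)(C)C(C)(C)C)(C)C#C[Zn]C | intermediate
21 | seco alkynol, open chain I–C9(CH2OSiMe2t-Bu)=C10H–C11H2–C1(CH3)(CH2CH2CH=CMe2)–C2≡C3–C4H(OH)–C5(CH3)=C6H–C7H(OSiEt3)–C8H2OSiEt3; 1S,4S,7S; 5E,9Z | CC(C)=CCC[C@](C/C=C(\I)CO[Si](C)(C)C(C)(C)C)(C)C#C[C@@H](O)/C(C)=C/[C@H](O[Si](CC)(CC)CC)CO[Si](CC)(CC)CC | intermediate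
22 | 3-methylbut-2-enoyl chloride | CC(C)=CC(=O)Cl | starting material
23 | seco alkynyl ester: 21 with C4–OC(O)CH=C(CH3)2; 1S,4S,7S; 5E,9Z | CC(C)=CCC[C@](C/C=C(\I)CO[Si](C)(C)C(C)(C)C)(C)C#C[C@@H](OC(=O)C=C(C)C)/C(C)=C/[C@H](O[Si](CC)(CC)CC)CO[Si](CC)(CC)CC | intermediate
24 | seco (2Z)-alkene ester: 23 with cis C2H=C3H; 1S,4R,7S (C4 descriptor change is formal); 2Z,5E,9Z | CC(C)=CCC[C@](C/C=C(\I)CO[Si](C)(C)C(C)(C)C)(C)/C=C\[C@@H](OC(=O)C=C(C)C)/C(C)=C/[C@H](O[Si](CC)(CC)CC)CO[Si](CC)(CC)CC | intermediate
25 | seco C8 aldehyde: 24 with C8H=O in place of C8H2OSiEt3; 1S,4R,7S | CC(C)=CCC[C@](C/C=C(\I)CO[Si](C)(C)C(C)(C)C)(C)/C=C\[C@@H](OC(=O)C=C(C)C)/C(C)=C/[C@H](O[Si](CC)(CC)CC)C=O | intermediate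
26 | alkenylchromium dichloride: 25 with CrCl2 on C9 in place of iodine (trivalent chromium) | CC(C)=CCC[C@](C/C=C(\[Cr](Cl)Cl)CO[Si](C)(C)C(C)(C)C)(C)/C=C\[C@@H](OC(=O)C=C(C)C)/C(C)=C/[C@H](O[Si](CC)(CC)CC)C=O | intermediate
27 | macrocyclic C8 carbinol: 11-membered ring C1–C11, C8H(OH) (both epimers), C7–OSiEt3, CH2OSiMe2t-Bu on C9, C4 3-methylbut-2-enoate; 1S,4R,7S; 2Z,5E,9Z | CC(C)=CCC[C@]1(C)/C=C\[C@@H](OC(=O)C=C(C)C)/C(C)=C/[C@H](O[Si](CC)(CC)CC)C(O)/C(CO[Si](C)(C)C(C)(C)C)=C\C1 | intermediate
28 | macrocyclic enone bis-silyl ether: 27 with C8=O; 1S,4R,7S | CC(C)=CCC[C@]1(C)/C=C\[C@@H](OC(=O)C=C(C)C)/C(C)=C/[C@H](O[Si](CC)(CC)CC)C(=O)/C(CO[Si](C)(C)C(C)(C)C)=C\C1 | intermediate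
29 | macrocyclic diol: 28 with free C7–OH and free CH2OH on C9; 1S,4R,7S; 2Z,5E,9Z | CC(C)=CCC[C@]1(C)/C=C\[C@@H](OC(=O)C=C(C)C)/C(C)=C/[C@H](O)C(=O)/C(CO)=C\C1 | intermediate
30 | CNP0163063.1: 29 with the 5,6-epoxide; 1S,4R,5S,6S,7S; 2Z,9Z | CC(C)=CCC[C@]1(C)/C=C\[C@@H](OC(=O)C=C(C)C)[C@]2(C)O[C@H]2[C@H](O)C(=O)/C(CO)=C\C1 | target

## Step count and risks

Total step count: 17 (West fragment, steps 1–7; East fragment, steps 8–9; union and endgame, steps 10–17).
Longest linear sequence: 15 steps (steps 1–7 and 10–17, from geraniol).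

Three steps most likely to fail:

Step 8 (the proposed new Pd‑catalysed asymmetric etherification with Et3SiOH). The silanol may self‑condense or transfer its silyl group to the alkoxide instead of forming the C7–O bond, or the branched selectivity and ee may be low. The fallback uses known chemistry and a different principle, resolution by hydrolysis instead of allylic substitution. It sets out from 15: hydrolytic kinetic resolution with the (R,R)-(salen)Co(OAc) complex (trivalent cobalt, 0.5 mol%) and 0.45 equiv of water gives (2S)-but-3-ene-1,2-diol F1 in at most half the mass but high ee. Bis‑silylation of this diol with Et3SiCl (2.2 equiv) and imidazole comes back to the route at 17.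

Step 12 (Lindlar semi‑hydrogenation beside an alkenyl iodide). The C9–I bond may be hydrogenolysed, or the hindered alkyne may stall. The fallback moves the reduction ahead of the acylation and avoids palladium and hydrogen. It sets out from 21: dicyclohexylborane (2.2 equiv, THF, 0 °C) converts the hydroxyl into its borinate and adds syn across C2≡C3 to give the alkenylborane borinate F2. Protonolysis with acetic acid then gives the (2Z)-allylic alcohol F3. Acylation of this alcohol with 22 and pyridine comes back to the route at 24.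

Step 14 (Ni/Cr closure of the 11‑membered ring). Oligomerisation or simple reduction of the aldehyde can compete with ring closure. The fallback replaces the carbonyl addition by a neutral acyl cross‑coupling that gives the ketone directly, so step 15 is not needed. It sets out from 25: oxidation with NaClO2, NaH2PO4 and 2‑methylbut‑2‑ene gives the seco carboxylic acid F4. EtSH, EDC·HCl and DMAP turn this acid into the S‑ethyl thioester F5. Me6Sn2 with Pd(PPh3)4 exchanges the iodide for tin to give the alkenylstannane thioester F6. Liebeskind–Srogl coupling of this stannane (Pd2(dba)3, tri(2‑furyl)phosphine, copper thiophene‑2‑carboxylate, THF, high dilution) closes the ring and comes back to the route at 28.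

## Further compounds

F1 | step 8 | (2S)-but-3-ene-1,2-diol | C=C[C@H](O)CO
F2 | step 12 | alkenylborane borinate from 21: dicyclohexylboryl on C3 (cis to H-2) and O4–B(cyclohexyl)2 | CC(C)=CCC[C@](C/C=C(\I)CO[Si](C)(C)C(C)(C)C)(C)/C=C(/B(C1CCCCC1)C1CCCCC1)[C@@H](OB(C1CCCCC1)C1CCCCC1)/C(C)=C/[C@H](O[Si](CC)(CC)CC)CO[Si](CC)(CC)CC
F3 | step 12 | seco (2Z)-allylic alcohol: 24 with free C4–OH (1S,4R,7S) | CC(C)=CCC[C@](C/C=C(\I)CO[Si](C)(C)C(C)(C)C)(C)/C=C\[C@@H](O)/C(C)=C/[C@H](O[Si](CC)(CC)CC)CO[Si](CC)(CC)CC
F4 | step 14 | seco C8 carboxylic acid: 25 with CO2H at C8 | CC(C)=CCC[C@](C/C=C(\I)CO[Si](C)(C)C(C)(C)C)(C)/C=C\[C@@H](OC(=O)C=C(C)C)/C(C)=C/[C@H](O[Si](CC)(CC)CC)C(=O)O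
F5 | step 14 | seco C8 S-ethyl thioester | CC(C)=CCC[C@](C/C=C(\I)CO[Si](C)(C)C(C)(C)C)(C)/C=C\[C@@H](OC(=O)C=C(C)C)/C(C)=C/[C@H](O[Si](CC)(CC)CC)C(=O)SCC
F6 | step 14 | seco C8 S-ethyl thioester with trimethylstannyl on C9 in place of iodine | CC(C)=CCC[C@](C/C=C(\[Sn](C)(C)C)CO[Si](C)(C)C(C)(C)C)(C)/C=C\[C@@H](OC(=O)C=C(C)C)/C(C)=C/[C@H](O[Si](CC)(CC)CC)C(=O)SCC
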